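**Plan** (upper flavan unit unprimed, rings A–C; lower unit primed, rings D–F)
1. Retrosynthesis: after removal of nine benzyl ethers, ring F is cut at O1'–C2' and at C3'–O (epoxide, then alkene), leaving a Z-allylic alcohol on the ring-D phenol. Further cuts are C4'–C3' (alkynyl addition to a ring-D aldehyde), C4a'–C4' (ortho-formylation) and C4–C8' (arylation of a catechin C4 cation).
2. Forward: rings A, B and C come intact from (−)-catechin; ring D is attached at C4, C3 is inverted, the C4'–C3'–C2'–ring E chain is joined to ring D, ring F closes last, and hydrogenolysis ends the route.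
3. Stereochemistry: C2 from (−)-catechin; C4 by arylation anti to the C3 hydroxyl; C3 by oxidation and hydride addition anti to both aryl groups; C4' by a BINOL–titanium alkynylation; C3' and C2' in the closure of ring F.
4. Enabling feature: in ring F (O1', C2', C3', C4') ring E at C2' is cis to the C3' hydroxyl and the C4' hydroxyl is trans to it. This is the pattern left by epoxidation of a Z-alkene from the face of the C4' hydroxyl followed by anti attack of the C8a' phenol oxygen on benzylic C2'.

Key step: step 15

Assumption: in step 12 the facial sense known for simple aryl aldehydes is taken to hold, (R)-BINOL leading to Re-face addition, which here gives the (R) carbinol; if the hindered aldehyde reverses it, (S)-BINOL is used.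
Remark: ether 3 is drawn 3,4-cis, the expected isomer; its C4 configuration is lost on ionisation in step 3 and has no bearing on the route.

Step 1
Reactants: 1 (−)-catechin
Product: 2 5,7-bis(benzyloxy)-2-[3,4-bis(benzyloxy)phenyl]chroman-3-ol (2S,3R)
Conditions: BnBr (4.4 equiv), K2CO3, DMF, 0 °C to rt
Reagents that add atoms: benzyl bromide, BrCc1ccccc1
Why: Williamson etherification in which K2CO3 deprotonates only the four phenols, so the C3 alcohol stays free and both stereocentres are untouched.

Step 2
Reactants: 2 tetra-O-benzyl-(−)-catechin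
Product: 3 4-(2-ethoxyethoxy) ether of 2 (2S,3R,4R; ether cis to the C3 hydroxyl)
Conditions: DDQ, 2-ethoxyethanol, CH2Cl2, rt
Reagents that add atoms: 2-ethoxyethanol, CCOCCO
Why: DDQ benzylic oxidation, in which hydride abstraction from C4 gives a cation stabilised by the 5,7-dioxygenated ring A that 2-ethoxyethanol traps.

Step 3
Reactants: 3 C4 ether; 4 3,5-bis(benzyloxy)phenol (3 equiv)
Product: 5 C4 adduct of the tetrabenzyl catechin core (2S,3R) carrying a 2-hydroxy-4,6-bis(benzyloxy)phenyl ring D at C4 cis to the C2 aryl and trans to the C3 hydroxyl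
Conditions: TMSOTf (cat.), CH2Cl2, −78 °C
Reagents that add atoms: none
Why: Friedel–Crafts arylation through the ring-A-stabilised C4 cation; the phenol should react at its carbon flanked by OH and OBn (less hindered than the carbon between two OBn, the same bias that favours C8 over C6 in 5,7-dibenzyloxyflavan nucleophiles) and from the face anti to the C3 hydroxyl, which sets C4 as 3,4-trans and 2,4-cis, while the excess of 4 limits double alkylation.

Step 4
Reactants: 5 ring-D phenol adduct
Product: 6 ring-D allyl ether of 5
Conditions: allyl bromide, K2CO3, acetone, reflux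
Reagents that add atoms: allyl bromide, C=CCBr
Why: Williamson etherification selective for the phenol over the secondary C3 alcohol, masking the phenol against the oxidant of step 5 and the benzylation of step 7.

Step 5
Reactants: 6 allyl ether
Product: 7 flavan-3-one (C3 ketone) of 6 in which the C2 and C4 aryl groups remain cis
Conditions: Dess–Martin periodinane, wet CH2Cl2, rt
Reagents that add atoms: none
Why: Dess–Martin oxidation of the secondary alcohol under near-neutral conditions, which should leave the enolisable C2 and C4 centres (already in the favoured 2,4-cis arrangement), the allyl ether and the benzyl ethers untouched.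

Step 6
Reactants: 7 flavan-3-one
Product: 8 all-cis alcohol (2S,3S; C2 aryl and C3 hydroxyl and C4 aryl on one face) still carrying the ring-D allyl ether
Conditions: LiBH(s-Bu)3, LiBr, THF, −78 °C; then H2O
Reagents that add atoms: none
Why: Ketone reduction by a bulky borohydride: the cis C2 and C4 aryl groups shield one face, so hydride should add from the other and place the C3 hydroxyl cis to both, the same oxidation–reduction inversion that converts catechin into epicatechin skeletons.

Step 7
Reactants: 8 all-cis alcohol
Product: 9 3-O-benzyl ether of 8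
Conditions: NaH, BnBr, n-Bu4NI (cat.), DMF, 0 °C to rt
Reagents that add atoms: benzyl bromide, BrCc1ccccc1
Why: Williamson etherification of the sodium alkoxide; the phenol is capped as its allyl ether, so only the C3 oxygen is benzylated.

Step 8
Reactants: 9 allyl ether
Product: 10 ring-D phenol (free hydroxyl on the future C8a')
Conditions: Pd(PPh3)4 (cat.), morpholine, THF, rt
Reagents that add atoms: none
Why: Tsuji–Trost-type deallylation in which zerovalent palladium ionises the aryl allyl ether to a π-allyl complex that morpholine captures, freeing the phenol under neutral conditions that benzyl ethers tolerate.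

Step 9
Reactants: 10 ring-D phenol
Product: 11 ring-D salicylaldehyde (formyl group on the future C4a' between the phenol and the 5'-benzyloxy group)
Conditions: MgCl2, Et3N, (CH2O)n, THF, reflux
Reagents that add atoms: formaldehyde (as paraformaldehyde), C=O
Why: Casnati–Skattebøl ortho-formylation, in which the magnesium phenoxide delivers formaldehyde through a six-membered transition state to the only free ortho carbon and a second formaldehyde oxidises the benzylic alkoxide by Oppenauer-type hydride transfer, so rings A, B and the para position of ring D should not react.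

Step 10
Reactants: 11 salicylaldehyde
Product: 12 tert-butyldimethylsilyl ether of 11
Conditions: TBSOTf, 2,6-lutidine, CH2Cl2, 0 °C
Reagents that add atoms: tert-butyldimethylsilyl triflate, CC(C)(C)[Si](C)(C)OS(=O)(=O)C(F)(F)F
Why: Silylation by the reactive silyl triflate of a hydroxyl that is hydrogen-bonded to the aldehyde and flanked by ring C; the silyl ether keeps the phenol from quenching the zinc reagent of step 12 and can later be removed without acid.

Step 11
Reactants: 13 3,4-bis(benzyloxy)benzaldehyde
Product: 14 1,2-bis(benzyloxy)-4-ethynylbenzene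
Conditions: dimethyl (1-diazo-2-oxopropyl)phosphonate, K2CO3, MeOH, rt
Reagents that add atoms: dimethyl (1-diazo-2-oxopropyl)phosphonate, CC(=O)C(=[N+]=[N-])P(=O)(OC)OC
Why: Seyferth–Gilbert homologation in its Ohira–Bestmann variant: methanolysis unmasks the diazomethylphosphonate anion, which adds to the aldehyde, eliminates dimethyl phosphate and rearranges through the alkylidene carbene to the terminal alkyne.

Step 12
Reactants: 12 silyl-protected aldehyde; 14 ring-E alkyne (3 equiv)
Product: 15 (R)-propargylic alcohol in which C4' carries OH and ring D (silyl ether) and the C3'≡C2' alkyne bearing ring E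
Conditions: 14, Et2Zn, toluene, reflux; then (R)-BINOL (40 mol%), Ti(OiPr)4 (50 mol%), 12, CH2Cl2, rt; aq. NH4Cl
Reagents that add atoms: none
Why: Catalytic asymmetric alkynylzinc addition in which the BINOL complex of tetravalent titanium activates the aldehyde and shields one face, so the arylalkynylzinc should add under catalyst control to give the (R) carbinol at C4', the upper-unit stereocentres being remote.

Step 13
Reactants: 15 propargylic alcohol
Product: 16 (R,Z)-allylic alcohol (C3'=C2' cis) carrying the ring-D silyl ether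
Conditions: H2 (1 atm), Pd/CaCO3 poisoned with Pb(OAc)2 (Lindlar catalyst), quinoline, EtOAc, rt
Reagents that add atoms: none
Why: Lindlar semi-hydrogenation: syn addition of hydrogen on the lead-poisoned palladium surface gives the Z-alkene, and quinoline holds back over-reduction and benzyl ether cleavage.

Step 14
Reactants: 16 silyl-protected Z-allylic alcohol
Product: 17 (R,Z)-allylic alcohol bearing the free C8a' phenol
Conditions: n-Bu4NF, AcOH (1:1), THF, 0 °C; used at once, base-washed glassware
Reagents that add atoms: none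
Why: Fluoride-induced cleavage of the aryl silyl ether (driven by the Si–F bond) buffered by acetic acid, so that neither a free phenoxide nor a strong acid is present to ionise the doubly activated allylic carbinol.

Step 15
Reactants: 17 Z-allylic alcohol on the ring-D phenol
Product: 19 nona-O-benzyl ether of the target bearing the free 3',4'-diol (2'R,3'R,4'S), via threo cis-epoxy alcohol 18 (not isolated)
Conditions: VO(acac)2 (5 mol%), t-BuOOH (anhydrous, in decane), CH2Cl2, −20 °C to rt; Et3N-deactivated silica
Reagents that add atoms: tert-butyl hydroperoxide, CC(C)(C)OO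
Why: t-BuOOH oxidises VO(acac)2 to a pentavalent vanadium alkoxide that binds the C4' hydroxyl and tert-butylperoxide and passes oxygen intramolecularly to the Z-alkene; the closest known reaction is the threo-selective vanadium epoxidation of Z-allylic secondary alcohols. Allylic 1,3-strain between the cis ring E and the C4' substituents, large here because both are aryl-bearing, holds C4'–H in the alkene plane, so oxygen arrives on the hydroxyl face and C3'–O becomes trans to C4'–O in the ring to come (control of C3'). The C8a' phenol then attacks C2' of epoxide 18 anti to the breaking C–O bond, helped by the Lewis-acidic vanadium, and closes ring F in a 6-endo-tet mode, as in the known cyclisation of o-hydroxybenzyl aryl epoxides to 2-arylchroman-3-ols; inversion at C2' turns the Z geometry into the 2',3'-cis relationship (control of C2'). The 6-endo path should beat 5-exo because C2' is benzylic to the electron-rich ring E, whereas C3' is deactivated and crowded by the adjacent C4' oxygen. The step needs syn facial selectivity, endo regioselectivity and a non-acidic medium; the first two rest on the Z geometry and the ring-E donor, the third on catalytic vanadium at low temperature, under which the ionisable C4' carbinol and the phenol should persist.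

Step 16
Reactants: 19 nonabenzyl ether
Product: 20 target compound CNP0114173.1
Conditions: H2 (1 atm), Pd(OH)2 on carbon, Et3N, THF/MeOH, rt
Reagents that add atoms: none
Why: Catalytic hydrogenolysis of all nine benzyl ethers; triethylamine keeps the medium non-acidic and slows benzylic C–OH cleavage, so the ring-F diol and the six stereocentres should survive.

**Compound list**
1 | (−)-catechin, (2S,3R)-2-(3,4-dihydroxyphenyl)chromane-3,5,7-triol | Oc1cc(O)c2c(c1)O[C@@H](c1ccc(O)c(O)c1)[C@H](O)C2 | starting material
2 | 5,7-bis(benzyloxy)-2-[3,4-bis(benzyloxy)phenyl]chroman-3-ol, (2S,3R) | c1ccccc1COc1cc(OCc3ccccc3)c2c(c1)O[C@@H](c1ccc(OCc3ccccc3)c(OCc3ccccc3)c1)[C@H](O)C2 | intermediate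
3 | 4-(2-ethoxyethoxy) ether of 2, (2S,3R,4R), ether cis to the C3 hydroxyl | c1ccccc1COc1cc(OCc3ccccc3)c2c(c1)O[C@@H](c1ccc(OCc3ccccc3)c(OCc3ccccc3)c1)[C@H](O)[C@@H]2OCCOCC | intermediate
4 | 3,5-bis(benzyloxy)phenol | Oc1cc(OCc2ccccc2)cc(OCc2ccccc2)c1 | starting material
5 | C4 adduct: core of 2 (2S,3R) with a 2-hydroxy-4,6-bis(benzyloxy)phenyl ring D at C4, cis to the C2 aryl, trans to the C3 hydroxyl | c1ccccc1COc1cc(OCc3ccccc3)c2c(c1)O[C@@H](c1ccc(OCc3ccccc3)c(OCc3ccccc3)c1)[C@H](O)[C@H]2c1c(O)cc(OCc3ccccc3)cc1OCc1ccccc1 | intermediate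
6 | ring-D allyl ether of 5 | c1ccccc1COc1cc(OCc3ccccc3)c2c(c1)O[C@@H](c1ccc(OCc3ccccc3)c(OCc3ccccc3)c1)[C@H](O)[C@H]2c1c(OCC=C)cc(OCc3ccccc3)cc1OCc1ccccc1 | intermediate
7 | flavan-3-one of 6, C2 and C4 aryl groups cis | c1ccccc1COc1cc(OCc3ccccc3)c2c(c1)O[C@@H](c1ccc(OCc3ccccc3)c(OCc3ccccc3)c1)C(=O)[C@H]2c1c(OCC=C)cc(OCc3ccccc3)cc1OCc1ccccc1 | intermediate
8 | all-cis alcohol, (2S,3S), C2 aryl, C3 hydroxyl and C4 aryl on one face; ring-D allyl ether | c1ccccc1COc1cc(OCc3ccccc3)c2c(c1)O[C@@H](c1ccc(OCc3ccccc3)c(OCc3ccccc3)c1)[C@@H](O)[C@H]2c1c(OCC=C)cc(OCc3ccccc3)cc1OCc1ccccc1 | intermediate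
9 | 3-O-benzyl ether of 8 | c1ccccc1COc1cc(OCc3ccccc3)c2c(c1)O[C@@H](c1ccc(OCc3ccccc3)c(OCc3ccccc3)c1)[C@@H](OCc1ccccc1)[C@H]2c1c(OCC=C)cc(OCc3ccccc3)cc1OCc1ccccc1 | intermediate
10 | ring-D phenol obtained from 9 by loss of the allyl group | c1ccccc1COc1cc(OCc3ccccc3)c2c(c1)O[C@@H](c1ccc(OCc3ccccc3)c(OCc3ccccc3)c1)[C@@H](OCc1ccccc1)[C@H]2c1c(O)cc(OCc3ccccc3)cc1OCc1ccccc1 | intermediate
11 | ring-D salicylaldehyde: formyl on C4a', ortho to the C8a' hydroxyl | c1ccccc1COc1cc(OCc3ccccc3)c2c(c1)O[C@@H](c1ccc(OCc3ccccc3)c(OCc3ccccc3)c1)[C@@H](OCc1ccccc1)[C@H]2c1c(O)c(C=O)c(OCc3ccccc3)cc1OCc1ccccc1 | intermediate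
12 | tert-butyldimethylsilyl ether of 11 | c1ccccc1COc1cc(OCc3ccccc3)c2c(c1)O[C@@H](c1ccc(OCc3ccccc3)c(OCc3ccccc3)c1)[C@@H](OCc1ccccc1)[C@H]2c1c(O[Si](C)(C)C(C)(C)C)c(C=O)c(OCc3ccccc3)cc1OCc1ccccc1 | intermediate
13 | 3,4-bis(benzyloxy)benzaldehyde | O=Cc1ccc(OCc2ccccc2)c(OCc2ccccc2)c1 | starting material
14 | 1,2-bis(benzyloxy)-4-ethynylbenzene | C#Cc1ccc(OCc2ccccc2)c(OCc2ccccc2)c1 | intermediate
15 | (R)-propargylic alcohol: C4'(OH) between ring D (silyl ether) and the alkyne bearing ring E | c1ccccc1COc1cc(OCc3ccccc3)c2c(c1)O[C@@H](c1ccc(OCc3ccccc3)c(OCc3ccccc3)c1)[C@@H](OCc1ccccc1)[C@H]2c1c(O[Si](C)(C)C(C)(C)C)c([C@H](O)C#Cc3ccc(OCc4ccccc4)c(OCc4ccccc4)c3)c(OCc3ccccc3)cc1OCc1ccccc1 | intermediate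
16 | (R,Z)-allylic alcohol, ring-D silyl ether | c1ccccc1COc1cc(OCc3ccccc3)c2c(c1)O[C@@H](c1ccc(OCc3ccccc3)c(OCc3ccccc3)c1)[C@@H](OCc1ccccc1)[C@H]2c1c(O[Si](C)(C)C(C)(C)C)c([C@H](O)/C=C\c3ccc(OCc4ccccc4)c(OCc4ccccc4)c3)c(OCc3ccccc3)cc1OCc1ccccc1 | intermediate
17 | (R,Z)-allylic alcohol with free C8a' phenol (precursor of the key step) | c1ccccc1COc1cc(OCc3ccccc3)c2c(c1)O[C@@H](c1ccc(OCc3ccccc3)c(OCc3ccccc3)c1)[C@@H](OCc1ccccc1)[C@H]2c1c(O)c([C@H](O)/C=C\c3ccc(OCc4ccccc4)c(OCc4ccccc4)c3)c(OCc3ccccc3)cc1OCc1ccccc1 | intermediate
18 | cis-epoxide (2'S,3'R) threo to the (4'S) carbinol, free C8a' phenol | c1ccccc1COc1cc(OCc3ccccc3)c2c(c1)O[C@@H](c1ccc(OCc3ccccc3)c(OCc3ccccc3)c1)[C@@H](OCc1ccccc1)[C@H]2c1c(O)c([C@H](O)[C@H]5O[C@H]5c3ccc(OCc4ccccc4)c(OCc4ccccc4)c3)c(OCc3ccccc3)cc1OCc1ccccc1 | intermediate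
19 | nona-O-benzyl ether of the target with free 3',4'-diol, (2'R,3'R,4'S) in ring F | c1ccccc1COc1cc(OCc3ccccc3)c2c(c1)O[C@@H](c1ccc(OCc3ccccc3)c(OCc3ccccc3)c1)[C@@H](OCc1ccccc1)[C@H]2c1c(OCc3ccccc3)cc(OCc3ccccc3)c2c1O[C@H](c1ccc(OCc3ccccc3)c(OCc3ccccc3)c1)[C@H](O)[C@H]2O | intermediate
20 | CNP0114173.1 | Oc1cc(O)c2c(c1)O[C@@H](c1ccc(O)c(O)c1)[C@@H](O)[C@H]2c1c(O)cc(O)c2c1O[C@H](c1ccc(O)c(O)c1)[C@H](O)[C@H]2O | target

**Total step count:** 16. **Longest linear sequence:** 15 steps (steps 1–10 and 12–16, from (−)-catechin); step 11 is a one-step side branch.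

**Steps most likely to fail**

Step 15. The vanadium peroxide may oxidise the electron-rich phenol or the carbinol instead of the alkene. The Z-allylic alcohol may ionise at C4' and close by dehydration to a 2H-chromene. The epoxide may open with loss of configuration at C2' or in the 5-exo mode, and facial selectivity may be incomplete. The fallback separates the two events while the phenol is masked, setting out from 16. Hydroxyl-directed epoxidation of 16 (VO(acac)2 and t-BuOOH, or NaHCO3-buffered m-CPBA, whose preferred geometry matches the in-plane C4'–H conformer of Z-allylic alcohols) should give the isolable silyl-protected threo cis-epoxy alcohol F1. With the phenol silylated, neither chromene formation nor phenol oxidation is possible at that stage. n-Bu4NF buffered with AcOH at low temperature then frees the phenol to give 18, which should close to 19 on its own or on brief contact with pyridinium p-toluenesulfonate. The route is rejoined at 19.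

Step 12. Addition to the hindered, electron-rich 2,6-dioxygenated aldehyde may be sluggish, facial control may be poor, or the silyl group may migrate to the new alkoxide. The fallback sets out from 12 and replaces catalyst-controlled C–C formation by reagent-controlled reduction. The lithium acetylide of 14 (n-BuLi, THF, −78 °C, cold quench) adds without stereocontrol to give 15 together with its C4' epimer, the (S)-propargylic alcohol F2. The mixture is oxidised with MnO2 to the ynone F3. Corey–Bakshi–Shibata reduction with the (S)-methyl oxazaborolidine and catecholborane at −78 °C, ring D acting as the large and the alkyne as the small group, should then return the (R) carbinol. The route is rejoined at 15.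

Step 3. The unsymmetrical phenol may react through the carbon between its two benzyloxy groups or through oxygen, the product may be alkylated a second time, or the 3,4-trans preference may erode. The fallback sets out from 3 and uses a regioconvergent nucleophile, 5-(benzyloxy)resorcinol (Oc1cc(O)cc(OCc2ccccc2)c1), under the same TMSOTf ionisation. Attack through a carbon between OH and OBn gives the 2,4-dihydroxy-6-benzyloxyphenyl adduct F4, and attack through the carbon between the two hydroxyls gives the 2,6-dihydroxy-4-benzyloxyphenyl adduct F5. A single O-benzylation (BnBr, 1 equiv, K2CO3, acetone) converts both into the same compound: in F4 the unhindered para hydroxyl reacts, in F5 either of the two equivalent ortho hydroxyls. The route is rejoined at 5.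

**Further compounds**
F1 | step 15 | silyl-protected threo cis-epoxy alcohol (ring-D tert-butyldimethylsilyl ether of 18) | c1ccccc1COc1cc(OCc3ccccc3)c2c(c1)O[C@@H](c1ccc(OCc3ccccc3)c(OCc3ccccc3)c1)[C@@H](OCc1ccccc1)[C@H]2c1c(O[Si](C)(C)C(C)(C)C)c([C@H](O)[C@H]5O[C@H]5c3ccc(OCc4ccccc4)c(OCc4ccccc4)c3)c(OCc3ccccc3)cc1OCc1ccccc1
F2 | step 12 | (S)-propargylic alcohol, C4' epimer of 15 | c1ccccc1COc1cc(OCc3ccccc3)c2c(c1)O[C@@H](c1ccc(OCc3ccccc3)c(OCc3ccccc3)c1)[C@@H](OCc1ccccc1)[C@H]2c1c(O[Si](C)(C)C(C)(C)C)c([C@@H](O)C#Cc3ccc(OCc4ccccc4)c(OCc4ccccc4)c3)c(OCc3ccccc3)cc1OCc1ccccc1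
F3 | step 12 | ynone (C4' ketone of 15) | c1ccccc1COc1cc(OCc3ccccc3)c2c(c1)O[C@@H](c1ccc(OCc3ccccc3)c(OCc3ccccc3)c1)[C@@H](OCc1ccccc1)[C@H]2c1c(O[Si](C)(C)C(C)(C)C)c(C(=O)C#Cc3ccc(OCc4ccccc4)c(OCc4ccccc4)c3)c(OCc3ccccc3)cc1OCc1ccccc1
F4 | step 3 | C4 adduct with a 2,4-dihydroxy-6-benzyloxyphenyl ring D | c1ccccc1COc1cc(OCc3ccccc3)c2c(c1)O[C@@H](c1ccc(OCc3ccccc3)c(OCc3ccccc3)c1)[C@H](O)[C@H]2c1c(O)cc(O)cc1OCc1ccccc1
F5 | step 3 | C4 adduct with a 2,6-dihydroxy-4-benzyloxyphenyl ring D | c1ccccc1COc1cc(OCc3ccccc3)c2c(c1)O[C@@H](c1ccc(OCc3ccccc3)c(OCc3ccccc3)c1)[C@H](O)[C@H]2c1c(O)cc(OCc3ccccc3)cc1O
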